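## Structural features

The target (40) is a resveratrol tetramer in which three trans-2,3-diaryl-2,3-dihydrobenzofurans stand in a row. Ring 1 is fused to the resorcinol ring of an (E)-4-hydroxystilbene (styryl on C4, hydroxyl on C6) and carries a 3,5-dihydroxyphenyl group on C3. C2 of ring 1 is bonded to C5 of the benzo ring of ring 2; C2 of ring 2 carries a 4-hydroxyphenyl group and C3 is bonded to C4 of the benzo ring of ring 3, which has a 3,5-dihydroxyphenyl group on C3, a 4-hydroxyphenyl group on C2 and a hydroxyl on C6. The six stereocentres form three vicinal C2/C3 pairs, each trans and each 2R,3R; the pairs are insulated from one another by arenes, except that C3 of ring 2 sits ortho to C3a of ring 3. Fragile sites are the nine phenols (air, base), the stilbene (light, and acid, under which the alkene can cyclise with the resorcinol ring on C3 of ring 1 or with a cation from ring 1), and each O1–C2 bond, a 4-oxybenzylic aryl ether that ionises under acid. The real difficulty is the bond between the secondary, stereogenic C3 of ring 2 and C4 of the ring-3 arene, whose neighbouring position C3a carries the substituted C3 of ring 3, together with setting three remote stereo-pairs in one absolute sense. The key step exploits the fact that this arene is a resorcinol, with oxygen on C6 and C7a and carbon on C4 and C3a: this is the pattern a 1,3-dioxygenated diene places on an alkynyl ketone, so the ring can be grown on an alkyne already attached to C3 of ring 2.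

## Logic of the disconnections

40 to 39: the nine O–CH3 bonds are cut. Methyl ethers survive every reagent in the route and all building blocks are sold as methyl ethers. The forward demand is a Lewis-acid cleavage that spares the stilbene and three benzylic C–O bonds.

39 to 35 + 36: O1–C2 and C2–C3 of ring 3 are cut. C2 with its aryl group is a one-carbon unit that can be delivered as a benzylidene from 36, and C3 then derives from a benzhydryl carbon. The gain is that both stereocentres of ring 3 are made last, from a precursor that is planar at that carbon (via 37). The forward step must be trans-selective and face-selective next to the stereocentre of ring 2.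

35 to 34 to 33 to 32: a C–S bond, a carbinol C–H bond and one O–CH3 bond are cut, leading back to the ketone the key step delivers. The demands are to tell the two phenols of 32 apart, to reduce a hindered diaryl ketone, and to exchange hydroxyl for sulfinate under weak acid with the stilbene present.

32 to 27 + 29 (key): C4–C5 and C3a–C7a of the ring-3 arene are cut. This removes the whole tetrasubstituted benzene and leaves an alkyne on C3 of ring 2, so the hindered aryl–C3 bond is never formed by coupling. The forward step must be regiospecific and neutral enough to leave the propargylic stereocentre untouched.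

27 to 25 + 26: the C(sp)–C(acyl) bond is cut, giving a terminal alkyne and a commercial acid chloride. The demand is coupling with minimal base.

25 to 23: the alkyne is traced to an ester by one-carbon homologation of the ester carbon. The ester is the group that the ring-2 closure requires and that allows cis-to-trans correction. The demand is that the aldehyde stage 24 is passed without scrambling C2.

23 to 21 + 22: the aryl–vinyl bond of the stilbene is cut. This keeps the alkene out of the cation-forming and carbene steps. The demand is coupling at a hindered bromide with retention of E geometry.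

21 to 19 to 18: C2–C3 of ring 2 is cut (C–H insertion), then the aryl–C bond to the diazo carbon. The ether oxygen, its CH2 and the C2 aryl group are already in place in 18, and a chiral catalyst sets the new centres. The demands are use of C–I before C–Br, an enantioselective insertion, and epimerisation at C3 only.

18 to 6 + 15: O1–C2 and C2–C3 of ring 1 are cut, by the same logic as for ring 3. This gives two planar fragments of similar size. The demand is an enantio- and trans-selective annulation.

6 to 5 to 2 + 3 (via 4), 2 to 1; 15 to 10 + 13, 10 to 9 to 7 + 8; 13 to 11; 36 to 8 + 13; 29 to 28: single C–C, C–S, C–O and O–Si bonds are cut, leading to commercial materials. The only demand is the ortho-selective ether cleavage that turns 1 into 2.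

## Other disconnections considered

Alternative 1: The cut is O1–C2 of ring 2. In the forward step the carboxylate of a 3-(2-hydroxyaryl)-2,3-diarylpropanoic acid is oxidised at an anode (Hofer–Moest pathway), CO2 is lost, and the 4-methoxybenzylic cation is captured by the ortho phenol to give A1, the 5-bromo ring-2 unit that already carries ring 3.
- In its favour: the oxidation needs no reagent. The cation closes to the more stable trans ring from either epimer at the carboxyl-bearing carbon, so no separate epimerisation is needed; on this point it is better than the chosen plan, which corrects ring 2 with base in step 10.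
- Against it: C3 of ring 2 must already be bonded to the complete ring-3 arene, so the hindered bond has to be made earlier by adding an ortho-disubstituted aryl nucleophile. The electron-rich arenes and ring 3 oxidise near the carboxylate potential. A1 still lacks ring 1 and the stilbene.
- Comparison: the trans outcome at ring 2 is equal in both plans. Mechanistically A1's ring closure is stereoconvergent while the chosen arene construction creates no stereocentre at all. In step economy Alternative 1 is no shorter, because ring 1 must then be built on the largest fragment.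

Alternative 2: The cut is three bonds of the benzo ring of ring 2 (C7a–C3a, C6–C7, C4–C5). In the forward step a tethered diyne (silyl-capped ynol ether and terminal alkyne joined through O1, C2 and C3) and the ethynyl group on C2 of a ring-1 fragment are cyclotrimerised on Cp*RuCl(cod) or [Rh(cod)2]BF4/BINAP. This gives A2, which needs protodesilylation at C7.
- In its favour: two rings and three bonds form in one step and two large fragments are united, which is better than the chosen key step in bond count and convergence. The hindered C3–arene bond is never made by coupling, which is equal to the chosen plan.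
- Against it: the diyne must carry both stereocentres of ring 2 and all of ring 3 in an open-chain ether with defined relative configuration. Secondary alkyl ynol ethers are thermally and acid labile. The position of the third alkyne (C5 or C6) rests on steric steering by silicon. The terminal alkyne can self-trimerise.
- Comparison: regiochemistry in the chosen plan is fixed electronically and in Alternative 2 sterically. The step saving in the key step of Alternative 2 is offset by the longer route to the diyne.

Alternative 3: The cut is C2–C3 of ring 2 as the last skeletal bond. In the forward step a hindered diaryl ketone hydrazone is oxidised with MnO2 to the diaryldiazomethane, which loses N2 on Rh2(PTAD)4; the donor/donor carbene inserts into the OCH2 bond of the 4-methoxybenzyl ether to give A3, one step from the target.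
- In its favour: it has the shortest end game and the latest union of a ring-1 half with a ring-3 half, needs no acceptor group and has no propargylic centre. In step count after fragment union and in convergence it is better than the chosen plan.
- Against it: hydrazone formation at a ketone flanked by an ortho ether and by C3a of ring 3 is slow. Insertions of this type favour the 2,3-cis ring, so an acid epimerisation with the stilbene present would follow. MnO2 and the carbene meet an electron-rich stilbene. The catalyst must override two existing stereo-pairs.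
- Comparison: the chosen plan fixes the trans relationship of ring 2 through an ester enolate before the hard arene exists. Alternative 3 is shorter but less certain in the cis/trans outcome at ring 2. The same reaction type is kept in reserve for the ring closures of steps 8 and 20.

Key step: step 15

Remark: the sense of induction of Rh2(S-PTTL)4 (step 10) and of sulfide 13 (steps 8 and 20) is assigned by analogy with simpler substrates; both are accessible as mirror images (13 from the (2R,5R)-diol), and nothing else changes if the antipode is the one that leads to the 2R,3R rings.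

Remark: alkynyl, cyclohexadienyl and aryl groups on C3 of ring 2 all rank below C3a, so that centre keeps the descriptor R from 21 to 40 although its substituent changes.

## Route

Step 1
Reactants: 1 2-bromo-4,6-dimethoxybenzaldehyde
Product: 2 2-bromo-6-hydroxy-4-methoxybenzaldehyde
Conditions: BCl3 (1.2 equiv), CH2Cl2, −78 → 0 °C; aq. work-up
Reagents that add atoms: none
Why: Boron chelates between the aldehyde oxygen and the ortho methoxy group, so chloride cleaves that methyl ether only (chelation-directed Lewis-acid ether cleavage); the para methoxy group and the C–Br bond are inert at this temperature.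

Step 2
Reactants: 2 2-bromo-6-hydroxy-4-methoxybenzaldehyde; 3 1-bromo-3,5-dimethoxybenzene
Product: 5 ring-1 ortho-hydroxybenzhydrol (racemic), via aryl Grignard reagent 4 (not isolated)
Conditions: 3, Mg, I2 (cat.), THF, reflux (4, 2.3 equiv); then 2, THF, 0 °C → rt; aq. NH4Cl
Reagents that add atoms: none
Why: Grignard addition to the salicylaldehyde (one equivalent of 4 is spent on the phenol); the carbinol centre is racemic and is erased when the quinone methide forms in step 8.

Step 3
Reactants: 5 ring-1 ortho-hydroxybenzhydrol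
Product: 6 ring-1 sulfone (racemic)
Conditions: p-TolSO2H (1.5 equiv), CH2Cl2, rt
Reagents that add atoms: p-toluenesulfinic acid, Cc1ccc(cc1)S(=O)O
Why: The ortho-hydroxybenzhydrol ionises under weak acid and is captured at sulfur by the sulfinate (substitution through the quinone methide/benzhydryl cation), giving the storable sulfone from which base regenerates the quinone methide; no alkene is present yet that could trap the cation.

Step 4
Reactants: 7 4-hydroxy-3-iodobenzaldehyde; 8 4-methoxybenzyl chloride
Product: 9 3-iodo-4-[(4-methoxyphenyl)methoxy]benzaldehyde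
Conditions: K2CO3, DMF, 50 °C
Reagents that add atoms: none
Why: Williamson ether synthesis on the phenoxide; the 4-methoxybenzyl group is not a protecting group here, since its CH2 becomes C2 of ring 2 and its arene the C2 aryl group.

Step 5
Reactants: 9 3-iodo-4-[(4-methoxyphenyl)methoxy]benzaldehyde
Product: 10 benzylic alcohol of 9
Conditions: NaBH4, MeOH–THF, 0 °C
Reagents that add atoms: none
Why: Hydride reduction of the aldehyde; aryl iodide and benzyl ether are inert.

Step 6
Reactants: 11 (2S,5S)-hexane-2,5-diol
Product: 13 (2R,5R)-2,5-dimethylthiolane, via dimesylate 12 (not isolated)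
Conditions: MsCl, Et3N, CH2Cl2, 0 °C; then Na2S·9H2O, DMSO, 25 °C
Reagents that add atoms: sodium sulfide, [Na+].[Na+].[S-2]
Why: Double mesylation and double SN2 displacement by sulfide with inversion at both carbons turns the (S,S)-diol into the (R,R)-thiolane; C2 symmetry makes the two sulfur lone pairs equivalent, so later S-alkylation gives a single salt.

Step 7
Reactants: 10 benzylic alcohol; 13 (2R,5R)-2,5-dimethylthiolane
Product: 15 chiral benzylsulfonium tetrafluoroborate, via benzylic chloride 14 (not isolated)
Conditions: MsCl, Et3N, CH2Cl2, 0 °C; then 13, NaBF4, acetone–H2O, rt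
Reagents that add atoms: sodium tetrafluoroborate, [Na+].F[B-](F)(F)F
Why: The electron-rich benzylic mesylate collapses to chloride 14 in the flask and alkylates the sulfide; exchange to tetrafluoroborate removes the nucleophilic counter-ion and gives a salt that can be crystallised.

Step 8
Reactants: 6 ring-1 sulfone; 15 chiral benzylsulfonium tetrafluoroborate
Product: 18 (2R,3R)-trans ring-1 dihydrobenzofuran with 4-bromo and 3-iodoaryl handles, via ortho-quinone methide 16 (not isolated), via sulfonium ylide 17 (not isolated)
Conditions: Cs2CO3 (3 equiv), CH2Cl2, 0 °C → rt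
Reagents that add atoms: none
Why: Proposed new method: carbonate releases quinone methide 16 from 6 (1,4-elimination of sulfinate) and ylide 17 from 15; the ylide carbon adds to the methide carbon (C2–C3, driven by rearomatisation) and the phenoxide then displaces the sulfide from the benzylic carbon with inversion (5-exo-tet, O1–C2), the two aryl groups ending trans because they stay apart in the open addition transition state; the C2-symmetric sulfide is expected to expose one face of the ylide, as in its benzylidene transfer to aldehydes, and so to set 2R,3R; the closest known reaction types are the [4+1] annulation of ortho-quinone methides from 2-(sulfonylalkyl)phenols with carbonyl-stabilised sulfonium ylides and with chiral ammonium ylides, and asymmetric epoxidation with chiral benzylsulfonium ylides.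

Step 9
Reactants: 18 ring-1 dihydrobenzofuran
Product: 19 aryl diazoacetate
Conditions: N2CHCO2Et (2 equiv), Pd(PPh3)4 (5 mol%), Et3N, n-Bu4NBr, MeCN, rt
Reagents that add atoms: ethyl diazoacetate, CCOC(=O)C=[N+]=[N-]
Why: Palladium-catalysed cross-coupling of an aryl iodide with ethyl diazoacetate (the diazo carbon is arylated with retention of N2); at room temperature zerovalent palladium inserts into C–I only, so the C–Br bond needed in step 11 is kept.

Step 10
Reactants: 19 aryl diazoacetate
Product: 21 (2R,3R)-trans ring-2 ethyl ester on the ring-1 bromide, via cis ester 20 (not isolated)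
Conditions: Rh2(S-PTTL)4 (dirhodium tetrakis[N-phthaloyl-(S)-tert-leucinate], 1 mol%), toluene, −60 °C → rt; then NaOEt (0.3 equiv), EtOH, rt
Reagents that add atoms: none
Why: The divalent-rhodium carbene inserts into the OCH2 bond five atoms away (intramolecular 1,5 C–H insertion at a site activated by oxygen and the anisyl ring), closing ring 2 as cis ester 20 with C2 set as R by the chiral carboxylate ligands; catalytic ethoxide then inverts only C3 through the ester enolate to the more stable trans isomer, which should be faster than expulsion of the aryloxide. Material from the minor enantiomer of 18 is now a diastereomer and is removed by chromatography.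

Step 11
Reactants: 21 trans ring-2 ester bromide; 22 [(E)-2-(4-methoxyphenyl)ethenyl]boronic acid
Product: 23 trans ring-2 ester carrying ring 1 and the stilbene
Conditions: Pd(OAc)2 (3 mol%), SPhos (6 mol%), K3PO4, toluene–H2O, 60 °C
Reagents that add atoms: none
Why: Suzuki–Miyaura coupling with retention of the E geometry of the vinylboron partner; the biaryl dialkylphosphine is chosen for the ortho-substituted bromide, and the alkene enters only after the cation-forming (step 3) and carbene (step 10) steps.

Step 12
Reactants: 23 trans ring-2 ester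
Product: 25 ring-2 3-ethynyl compound, via aldehyde 24 (not isolated)
Conditions: i-Bu2AlH (1.1 equiv), CH2Cl2, −78 °C; then MeOH, K2CO3, MeC(O)C(N2)P(O)(OMe)2, −78 °C → rt
Reagents that add atoms: dimethyl (1-diazo-2-oxopropyl)phosphonate, COP(=O)(OC)C(=[N+]=[N-])C(C)=O
Why: Half-reduction of the ester gives an aluminium hemiacetal that releases aldehyde 24 on methanolysis, and 24 is homologated in the same flask by Seyferth–Gilbert reaction with the Ohira–Bestmann reagent; C3 can only equilibrate towards the trans arrangement it already has, and not isolating 24 limits loss by enolisation.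

Step 13
Reactants: 25 ring-2 3-ethynyl compound; 26 3,5-dimethoxybenzoyl chloride
Product: 27 alkynyl ketone (key-step substrate)
Conditions: PdCl2(PPh3)2 (2 mol%), CuI (4 mol%), Et3N (1.2 equiv), THF, rt
Reagents that add atoms: none
Why: Acylative Sonogashira coupling (copper acetylide, transmetalation to the acylpalladium chloride, reductive elimination); one equivalent of amine at room temperature is used to avoid propargyl-to-allenyl isomerisation of the ynone.

Step 14
Reactants: 28 methyl 3-(trimethylsilyloxy)but-2-enoate
Product: 29 1-methoxy-1,3-bis(trimethylsilyloxy)buta-1,3-diene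
Conditions: LiN(i-Pr)2, THF, −78 °C; Me3SiCl, −78 → 0 °C; distilled
Reagents that add atoms: chlorotrimethylsilane, C[Si](C)(C)Cl
Why: γ-Deprotonation of the vinylogous ester gives the dienolate, which is silylated on the ester oxygen to the mixed ketene acetal; the diene is moisture-sensitive and is used at once.

Step 15
Reactants: 27 alkynyl ketone; 29 1-methoxy-1,3-bis(trimethylsilyloxy)buta-1,3-diene
Product: 32 2,4-dihydroxybenzophenone with ring 2 ortho to the ketone, via cycloadduct 30 (not isolated), via bis(trimethylsilyl) ether 31 (not isolated)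
Conditions: 29 (3 equiv), toluene, 25 → 60 °C; then 0.5 M HCl, THF, 0 °C
Reagents that add atoms: none
Why: The electron-rich diene and the electron-poor ynone combine in a normal-demand, asynchronous Diels–Alder reaction: the CH2 terminus of 29, its most nucleophilic carbon, bonds to the β-carbon of the ynone (the future C4–C5 bond) and the ketene-acetal carbon to the α-carbon (C3a–C7a), giving cyclohexa-1,4-diene 30. Loss of methanol across the ring (methoxide from the ketal carbon, hydrogen from the CH2 group) aromatises 30 to bis-silyl ether 31, and dilute acid frees the two phenols of 32. The closest known reaction type is the cycloaddition–aromatisation of 1-alkoxy-1,3-bis(silyloxy)buta-1,3-dienes with propiolates, acetylenedicarboxylates and alkynyl ketones to give resorcinols. The one ring that closes is the benzene ring of ring 3, by intermolecular [4+2] closure in which both new σ bonds end on the former alkyne carbons. No stereocentre is made: the ketal carbon of 30 is transient and the four existing centres are spectators. The step needs regioselectivity (both oxygens meta to the ring-2 substituent, the ketone ortho to a hydroxyl), which the polarisation of the two partners secures; the other orientation would also force the fully substituted ketal carbon against the branched C3 of ring 2. It needs chemoselectivity for the ynone over the stilbene and the arenes, which an alkene without an acceptor group cannot contest at 60 °C. It finally needs the propargylic C3–H of ring 2 to stay untouched, which neutral, aprotic, base-free conditions ensure; once the arene exists this hydrogen is no longer activated.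

Step 16
Reactants: 32 2,4-dihydroxybenzophenone
Product: 33 2-hydroxy-4-methoxybenzophenone
Conditions: MeI (1.1 equiv), K2CO3 (1.1 equiv), acetone, rt
Reagents that add atoms: iodomethane, CI
Why: The para hydroxyl is the more acidic and is free of the hydrogen bond that ties the ortho hydroxyl to the ketone, so one equivalent of base and MeI alkylates it selectively (regioselective Williamson methylation of a 2,4-dihydroxybenzophenone).

Step 17
Reactants: 33 2-hydroxy-4-methoxybenzophenone
Product: 34 ring-3 ortho-hydroxybenzhydrol (both carbinol epimers)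
Conditions: NaBH4, THF–MeOH, 0 °C
Reagents that add atoms: none
Why: Hydride reduction of the diaryl ketone; the carbinol configuration is of no consequence, and low temperature avoids further reduction through the quinone methide.

Step 18
Reactants: 34 ring-3 ortho-hydroxybenzhydrol
Product: 35 ring-3 sulfone (both epimers)
Conditions: p-TolSO2H (2 equiv), CH2Cl2, 0 °C → rt
Reagents that add atoms: p-toluenesulfinic acid, Cc1ccc(cc1)S(=O)O
Why: Same substitution as step 3; the weak sulfinic acid suffices for this doubly activated benzhydrol, the sulfinate should trap the cation faster than the remote stilbene or arenes can, and both epimers converge on quinone methide 37.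

Step 19
Reactants: 8 4-methoxybenzyl chloride; 13 (2R,5R)-2,5-dimethylthiolane
Product: 36 chiral 4-methoxybenzylsulfonium tetrafluoroborate
Conditions: NaBF4, acetone–H2O, rt
Reagents that add atoms: sodium tetrafluoroborate, [Na+].F[B-](F)(F)F
Why: S-Alkylation of the sulfide by the reactive benzylic chloride, driven by exchange to the tetrafluoroborate salt.

Step 20
Reactants: 35 ring-3 sulfone; 36 chiral 4-methoxybenzylsulfonium tetrafluoroborate
Product: 39 nona-O-methyl ether of the target, via ortho-quinone methide 37 (not isolated), via sulfonium ylide 38 (not isolated)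
Conditions: Cs2CO3 (3 equiv), CH2Cl2, 0 °C → rt
Reagents that add atoms: none
Why: Proposed new method: as in step 8, base gives quinone methide 37 and ylide 38, conjugate addition forms C2–C3 of ring 3 and the phenoxide closes O1–C2 by displacement of the sulfide with inversion, trans for the same steric reason; the face of 37 is biased both by the chiral ylide and by the adjacent C3 of ring 2, the sulfide enantiomer being the one that reinforces the substrate bias towards 2R,3R; the closest known reaction types are the [4+1] annulation of ortho-quinone methides with stabilised sulfonium or chiral ammonium ylides and asymmetric benzylidene transfer from chiral sulfonium ylides.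

Step 21
Reactants: 39 nona-O-methyl ether
Product: 40 target, all-(2R,3R) tetramer
Conditions: BBr3 (30 equiv), CH2Cl2, −78 → 0 °C; MeOH at −78 °C, then aq. NaHCO3
Reagents that add atoms: none
Why: Lewis-acid cleavage of the nine aryl methyl ethers (boron coordinates oxygen, bromide attacks methyl), a deprotection established for permethylated oligostilbenes that contain trans-2,3-diaryldihydrobenzofurans; every ring is already the more stable trans isomer, so reversible O1–C2 ionisation cannot change it, and the cold, buffered quench limits the time the stilbene spends in protic acid.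

## Compound list

In the names, W = (2R,3R)-4-bromo-3-(3,5-dimethoxyphenyl)-6-methoxy-2,3-dihydro-1-benzofuran-2-yl; U = (2R,3R)-3-(3,5-dimethoxyphenyl)-6-methoxy-4-[(E)-2-(4-methoxyphenyl)ethenyl]-2,3-dihydro-1-benzofuran-2-yl; V = (2R,3R)-2-(4-methoxyphenyl)-5-U-2,3-dihydro-1-benzofuran-3-yl.

1 | 2-bromo-4,6-dimethoxybenzaldehyde | COc1cc(OC)c(C=O)c(Br)c1 | starting material
2 | 2-bromo-6-hydroxy-4-methoxybenzaldehyde | COc1cc(O)c(C=O)c(Br)c1 | intermediate
3 | 1-bromo-3,5-dimethoxybenzene | COc1cc(Br)cc(OC)c1 | starting material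
4 | (3,5-dimethoxyphenyl)magnesium bromide (not isolated) | COc1cc([Mg]Br)cc(OC)c1 | intermediate
5 | 3-bromo-2-[(3,5-dimethoxyphenyl)(hydroxy)methyl]-5-methoxyphenol (racemic) | COc1cc(O)c(C(O)c2cc(OC)cc(OC)c2)c(Br)c1 | intermediate
6 | 3-bromo-2-[(3,5-dimethoxyphenyl)(4-methylbenzenesulfonyl)methyl]-5-methoxyphenol (racemic) | COc1cc(O)c(C(c2cc(OC)cc(OC)c2)S(=O)(=O)c2ccc(C)cc2)c(Br)c1 | intermediate
7 | 4-hydroxy-3-iodobenzaldehyde | O=Cc1ccc(O)c(I)c1 | starting material
8 | 1-(chloromethyl)-4-methoxybenzene | COc1ccc(CCl)cc1 | starting material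
9 | 3-iodo-4-[(4-methoxyphenyl)methoxy]benzaldehyde | COc1ccc(COc2ccc(C=O)cc2I)cc1 | intermediate
10 | {3-iodo-4-[(4-methoxyphenyl)methoxy]phenyl}methanol | COc1ccc(COc2ccc(CO)cc2I)cc1 | intermediate
11 | (2S,5S)-hexane-2,5-diol | C[C@H](O)CC[C@H](C)O | starting material
12 | (2S,5S)-hexane-2,5-diyl dimethanesulfonate (not isolated) | C[C@H](OS(C)(=O)=O)CC[C@H](C)OS(C)(=O)=O | intermediate
13 | (2R,5R)-2,5-dimethylthiolane | C[C@@H]1CC[C@@H](C)S1 | intermediate
14 | 4-(chloromethyl)-2-iodo-1-[(4-methoxyphenyl)methoxy]benzene (not isolated) | COc1ccc(COc2ccc(CCl)cc2I)cc1 | intermediate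
15 | (2R,5R)-1-({3-iodo-4-[(4-methoxyphenyl)methoxy]phenyl}methyl)-2,5-dimethylthiolan-1-ium tetrafluoroborate | C[C@@H]1CC[C@@H](C)[S+]1Cc1ccc(OCc2ccc(OC)cc2)c(I)c1.F[B-](F)(F)F | intermediate
16 | 5-bromo-6-[(3,5-dimethoxyphenyl)methylidene]-3-methoxycyclohexa-2,4-dien-1-one (not isolated) | COC1=CC(=O)C(=Cc2cc(OC)cc(OC)c2)C(Br)=C1 | intermediate
17 | [(2R,5R)-2,5-dimethylthiolan-1-ium-1-yl]{3-iodo-4-[(4-methoxyphenyl)methoxy]phenyl}methanide (not isolated) | C[C@@H]1CC[C@@H](C)[S+]1[CH-]c1ccc(OCc2ccc(OC)cc2)c(I)c1 | intermediate
18 | (2R,3R)-4-bromo-3-(3,5-dimethoxyphenyl)-2-{3-iodo-4-[(4-methoxyphenyl)methoxy]phenyl}-6-methoxy-2,3-dihydro-1-benzofuran | Brc1cc(OC)cc2c1[C@@H](c1cc(OC)cc(OC)c1)[C@H](c1ccc(OCc3ccc(OC)cc3)c(I)c1)O2 | intermediate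
19 | ethyl diazo{2-[(4-methoxyphenyl)methoxy]-5-W-phenyl}acetate | Brc1cc(OC)cc2c1[C@@H](c1cc(OC)cc(OC)c1)[C@H](c1ccc(OCc3ccc(OC)cc3)c(c1)C(=[N+]=[N-])C(=O)OCC)O2 | intermediate
20 | ethyl (2R,3S)-2-(4-methoxyphenyl)-5-W-2,3-dihydro-1-benzofuran-3-carboxylate (cis, not isolated) | Brc1cc(OC)cc2c1[C@@H](c1cc(OC)cc(OC)c1)[C@H](c1ccc3c(c1)[C@H](C(=O)OCC)[C@H](c1ccc(OC)cc1)O3)O2 | intermediate
21 | ethyl (2R,3R)-2-(4-methoxyphenyl)-5-W-2,3-dihydro-1-benzofuran-3-carboxylate (trans) | Brc1cc(OC)cc2c1[C@@H](c1cc(OC)cc(OC)c1)[C@H](c1ccc3c(c1)[C@@H](C(=O)OCC)[C@H](c1ccc(OC)cc1)O3)O2 | intermediate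
22 | [(E)-2-(4-methoxyphenyl)ethenyl]boronic acid | COc1ccc(/C=C/B(O)O)cc1 | starting material
23 | ethyl (2R,3R)-2-(4-methoxyphenyl)-5-U-2,3-dihydro-1-benzofuran-3-carboxylate | COc1ccc(/C=C/c2cc(OC)cc3c2[C@@H](c2cc(OC)cc(OC)c2)[C@H](c2ccc4c(c2)[C@@H](C(=O)OCC)[C@H](c2ccc(OC)cc2)O4)O3)cc1 | intermediate
24 | (2R,3R)-2-(4-methoxyphenyl)-5-U-2,3-dihydro-1-benzofuran-3-carbaldehyde (not isolated) | COc1ccc(/C=C/c2cc(OC)cc3c2[C@@H](c2cc(OC)cc(OC)c2)[C@H](c2ccc4c(c2)[C@@H](C=O)[C@H](c2ccc(OC)cc2)O4)O3)cc1 | intermediate
25 | (2R,3R)-3-ethynyl-2-(4-methoxyphenyl)-5-U-2,3-dihydro-1-benzofuran | COc1ccc(/C=C/c2cc(OC)cc3c2[C@@H](c2cc(OC)cc(OC)c2)[C@H](c2ccc4c(c2)[C@@H](C#C)[C@H](c2ccc(OC)cc2)O4)O3)cc1 | intermediate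
26 | 3,5-dimethoxybenzoyl chloride | COc1cc(cc(OC)c1)C(Cl)=O | starting material
27 | 1-(3,5-dimethoxyphenyl)-3-V-prop-2-yn-1-one | COc1ccc(/C=C/c2cc(OC)cc3c2[C@@H](c2cc(OC)cc(OC)c2)[C@H](c2ccc4c(c2)[C@@H](C#CC(=O)c2cc(OC)cc(OC)c2)[C@H](c2ccc(OC)cc2)O4)O3)cc1 | intermediate
28 | methyl 3-(trimethylsilyloxy)but-2-enoate (E/Z mixture) | COC(=O)C=C(C)O[Si](C)(C)C | starting material
29 | 1-methoxy-1,3-bis(trimethylsilyloxy)buta-1,3-diene | COC(O[Si](C)(C)C)=CC(=C)O[Si](C)(C)C | intermediate
30 | (3,5-dimethoxyphenyl)[6-methoxy-4,6-bis(trimethylsilyloxy)-2-V-cyclohexa-1,4-dien-1-yl]methanone (both epimers at C6 of the new ring, not isolated) | COc1ccc(/C=C/c2cc(OC)cc3c2[C@@H](c2cc(OC)cc(OC)c2)[C@H](c2ccc4c(c2)[C@@H](C2=C(C(=O)c5cc(OC)cc(OC)c5)C(OC)(O[Si](C)(C)C)C=C(O[Si](C)(C)C)C2)[C@H](c2ccc(OC)cc2)O4)O3)cc1 | intermediate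
31 | [2,4-bis(trimethylsilyloxy)-6-V-phenyl](3,5-dimethoxyphenyl)methanone (not isolated) | COc1ccc(/C=C/c2cc(OC)cc3c2[C@@H](c2cc(OC)cc(OC)c2)[C@H](c2ccc4c(c2)[C@@H](c2cc(O[Si](C)(C)C)cc(O[Si](C)(C)C)c2C(=O)c2cc(OC)cc(OC)c2)[C@H](c2ccc(OC)cc2)O4)O3)cc1 | intermediate
32 | (2,4-dihydroxy-6-V-phenyl)(3,5-dimethoxyphenyl)methanone | COc1ccc(/C=C/c2cc(OC)cc3c2[C@@H](c2cc(OC)cc(OC)c2)[C@H](c2ccc4c(c2)[C@@H](c2cc(O)cc(O)c2C(=O)c2cc(OC)cc(OC)c2)[C@H](c2ccc(OC)cc2)O4)O3)cc1 | intermediate
33 | (2-hydroxy-4-methoxy-6-V-phenyl)(3,5-dimethoxyphenyl)methanone | COc1ccc(/C=C/c2cc(OC)cc3c2[C@@H](c2cc(OC)cc(OC)c2)[C@H](c2ccc4c(c2)[C@@H](c2cc(OC)cc(O)c2C(=O)c2cc(OC)cc(OC)c2)[C@H](c2ccc(OC)cc2)O4)O3)cc1 | intermediate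
34 | 2-[(3,5-dimethoxyphenyl)(hydroxy)methyl]-5-methoxy-3-V-phenol (both carbinol epimers) | COc1ccc(/C=C/c2cc(OC)cc3c2[C@@H](c2cc(OC)cc(OC)c2)[C@H](c2ccc4c(c2)[C@@H](c2cc(OC)cc(O)c2C(O)c2cc(OC)cc(OC)c2)[C@H](c2ccc(OC)cc2)O4)O3)cc1 | intermediate
35 | 2-[(3,5-dimethoxyphenyl)(4-methylbenzenesulfonyl)methyl]-5-methoxy-3-V-phenol (both epimers) | COc1ccc(/C=C/c2cc(OC)cc3c2[C@@H](c2cc(OC)cc(OC)c2)[C@H](c2ccc4c(c2)[C@@H](c2cc(OC)cc(O)c2C(c2cc(OC)cc(OC)c2)S(=O)(=O)c2ccc(C)cc2)[C@H](c2ccc(OC)cc2)O4)O3)cc1 | intermediate
36 | (2R,5R)-1-[(4-methoxyphenyl)methyl]-2,5-dimethylthiolan-1-ium tetrafluoroborate | C[C@@H]1CC[C@@H](C)[S+]1Cc1ccc(OC)cc1.F[B-](F)(F)F | intermediate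
37 | 6-[(3,5-dimethoxyphenyl)methylidene]-3-methoxy-5-V-cyclohexa-2,4-dien-1-one (not isolated) | COc1ccc(/C=C/c2cc(OC)cc3c2[C@@H](c2cc(OC)cc(OC)c2)[C@H](c2ccc4c(c2)[C@@H](C2=CC(OC)=CC(=O)C2=Cc2cc(OC)cc(OC)c2)[C@H](c2ccc(OC)cc2)O4)O3)cc1 | intermediate
38 | [(2R,5R)-2,5-dimethylthiolan-1-ium-1-yl](4-methoxyphenyl)methanide (not isolated) | C[C@@H]1CC[C@@H](C)[S+]1[CH-]c1ccc(OC)cc1 | intermediate
39 | (2R,3R)-3-(3,5-dimethoxyphenyl)-6-methoxy-2-(4-methoxyphenyl)-4-V-2,3-dihydro-1-benzofuran (nona-O-methyl ether of the target) | COc1ccc(/C=C/c2cc(OC)cc3c2[C@@H](c2cc(OC)cc(OC)c2)[C@H](c2ccc4c(c2)[C@@H](c2cc(OC)cc5c2[C@@H](c2cc(OC)cc(OC)c2)[C@H](c2ccc(OC)cc2)O5)[C@H](c2ccc(OC)cc2)O4)O3)cc1 | intermediate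
40 | (2R,3R)-3-(3,5-dihydroxyphenyl)-2-(4-hydroxyphenyl)-4-{(2R,3R)-5-[(2R,3R)-3-(3,5-dihydroxyphenyl)-6-hydroxy-4-[(E)-2-(4-hydroxyphenyl)ethenyl]-2,3-dihydro-1-benzofuran-2-yl]-2-(4-hydroxyphenyl)-2,3-dihydro-1-benzofuran-3-yl}-2,3-dihydro-1-benzofuran-6-ol | Oc1ccc(/C=C/c2cc(O)cc3c2[C@@H](c2cc(O)cc(O)c2)[C@H](c2ccc4c(c2)[C@@H](c2cc(O)cc5c2[C@@H](c2cc(O)cc(O)c2)[C@H](c2ccc(O)cc2)O5)[C@H](c2ccc(O)cc2)O4)O3)cc1 | target

## Step count and least certain steps

Total step count: 21. Longest linear sequence: 15 steps (1 → 2 → 5 → 6 → 18 → 19 → 21 → 23 → 25 → 27 → 32 → 33 → 34 → 35 → 39 → 40).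

Step 8 (ring 1 by ylide annulation). The likely failures are poor facial selectivity in the addition of the ylide to the planar quinone methide, which would lower the enantiomeric purity of ring 1, and benzyl transfer from the sulfonium salt to the phenoxide before the quinone methide forms. The fallback sets out from 5 and returns at 18. 5 is oxidised with MnO2 (CH2Cl2, rt) to the 2-hydroxybenzophenone F1. F1 is O-alkylated with chloride 14 (made as in step 7, used crude; K2CO3, DMF, 50 °C) to the benzyl ether F2, which is condensed with N2H4·H2O (EtOH, AcOH cat., reflux) to the hydrazone F3. Oxidation with MnO2 followed by Rh2(R-PTAD)4 (dirhodium tetrakis[(R)-(1-adamantyl)(phthalimido)acetate], or its mirror image as the sense of induction requires), with loss of N2, should close ring 1 by donor/donor carbene insertion into the OCH2 bond as the 2,3-cis dihydrobenzofuran F4. Reversible O1–C2 ionisation with a catalytic Lewis acid (BF3·OEt2, CH2Cl2, −40 °C) should then give the trans isomer 18; the primary 4-methoxybenzyl ether ionises less readily than the secondary ring ether but has to be watched.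

Step 20 (ring 3 by ylide annulation). The likely failures are a mismatch between the facial preference imposed by C3 of ring 2 next to the methide carbon and that of the chiral ylide, and slow addition to the hindered quinone methide, which would let it oligomerise or add water. The fallback sets out from 33 and returns at 39. 33 is O-alkylated with 8 (K2CO3, DMF, 60 °C) to the 4-methoxybenzyl ether F5 and converted with N2H4·H2O into the hydrazone F6. MnO2 and then Rh2(R-PTAD)4 should give, by carbene insertion into the OCH2 bond, the isomer F7 of 39 that is cis at ring 3. Epimerisation at C2 of ring 3 (BF3·OEt2 cat., CH2Cl2, −40 °C, short contact because of the stilbene) should lead to 39.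

Step 15 (key step). The likely failures are isomerisation of the ynone to an allenyl ketone by traces of base before cycloaddition, which would destroy C3 of ring 2, steric retardation at the branched β-carbon, and conjugate addition of the diene without ring closure. The fallback sets out from 25 and returns at 34, moving the aryl ketone carbon–aryl bond to a later Grignard addition so that a smaller, more reactive dienophile is used. 25 is deprotonated (n-BuLi, THF, −78 °C) and formylated with DMF (inverse quench into aq. KH2PO4) to the alkynal F8. F8 is combined with 29 (toluene, rt) and worked up with dilute acid as in step 15 to give the 2,4-dihydroxybenzaldehyde F9. F9 is methylated at the para hydroxyl (MeI, K2CO3, acetone) to the 2-hydroxy-4-methoxybenzaldehyde F10, and addition of 4 (3 equiv, THF, 0 °C) gives 34.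

Step 21 (global demethylation). The likely failures are acid-promoted cyclisation, in which the styryl double bond, once protonated or once ring 1 has opened at O1–C2, is attacked within the molecule and the ring-1 region rearranges irreversibly, and incomplete cleavage of nine ethers. The fallback sets out from 39 and returns at 40, taking the alkene out before the Lewis acid and rebuilding it under basic conditions. Lemieux–Johnson cleavage of 39 (OsO4 cat., NaIO4, 2,6-lutidine, dioxane–H2O) gives the ring-1 4-carbaldehyde F11. BBr3 (CH2Cl2, −78 → 0 °C) should demethylate it to the octahydroxy aldehyde F12, which is silylated (t-BuMe2SiCl, imidazole, DMF) to the octakis(silyl ether) F13. Horner–Wadsworth–Emmons olefination with diethyl {[4-(tert-butyldimethylsilyloxy)phenyl]methyl}phosphonate (NaH, THF, 0 °C → rt) should give the (E)-stilbene nonakis(silyl ether) F14, and n-Bu4NF buffered with AcOH (THF, 0 °C) then gives 40.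

## Further compounds

F1 | step 8 | (2-bromo-6-hydroxy-4-methoxyphenyl)(3,5-dimethoxyphenyl)methanone | COc1cc(O)c(C(=O)c2cc(OC)cc(OC)c2)c(Br)c1
F2 | step 8 | [2-bromo-6-({3-iodo-4-[(4-methoxyphenyl)methoxy]phenyl}methoxy)-4-methoxyphenyl](3,5-dimethoxyphenyl)methanone | COc1cc(OCc2ccc(OCc3ccc(OC)cc3)c(I)c2)c(C(=O)c2cc(OC)cc(OC)c2)c(Br)c1
F3 | step 8 | hydrazone of F2 | COc1cc(OCc2ccc(OCc3ccc(OC)cc3)c(I)c2)c(C(=NN)c2cc(OC)cc(OC)c2)c(Br)c1
F4 | step 8 | (2S,3R)-4-bromo-3-(3,5-dimethoxyphenyl)-2-{3-iodo-4-[(4-methoxyphenyl)methoxy]phenyl}-6-methoxy-2,3-dihydro-1-benzofuran (cis) | Brc1cc(OC)cc2c1[C@@H](c1cc(OC)cc(OC)c1)[C@@H](c1ccc(OCc3ccc(OC)cc3)c(I)c1)O2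
F5 | step 20 | {4-methoxy-2-[(4-methoxyphenyl)methoxy]-6-V-phenyl}(3,5-dimethoxyphenyl)methanone | COc1ccc(/C=C/c2cc(OC)cc3c2[C@@H](c2cc(OC)cc(OC)c2)[C@H](c2ccc4c(c2)[C@@H](c2cc(OC)cc(OCc5ccc(OC)cc5)c2C(=O)c2cc(OC)cc(OC)c2)[C@H](c2ccc(OC)cc2)O4)O3)cc1
F6 | step 20 | hydrazone of F5 | COc1ccc(/C=C/c2cc(OC)cc3c2[C@@H](c2cc(OC)cc(OC)c2)[C@H](c2ccc4c(c2)[C@@H](c2cc(OC)cc(OCc5ccc(OC)cc5)c2C(=NN)c2cc(OC)cc(OC)c2)[C@H](c2ccc(OC)cc2)O4)O3)cc1
F7 | step 20 | (2S,3R)-3-(3,5-dimethoxyphenyl)-6-methoxy-2-(4-methoxyphenyl)-4-V-2,3-dihydro-1-benzofuran (cis at ring 3) | COc1ccc(/C=C/c2cc(OC)cc3c2[C@@H](c2cc(OC)cc(OC)c2)[C@H](c2ccc4c(c2)[C@@H](c2cc(OC)cc5c2[C@@H](c2cc(OC)cc(OC)c2)[C@@H](c2ccc(OC)cc2)O5)[C@H](c2ccc(OC)cc2)O4)O3)cc1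
F8 | step 15 | 3-V-prop-2-ynal | COc1ccc(/C=C/c2cc(OC)cc3c2[C@@H](c2cc(OC)cc(OC)c2)[C@H](c2ccc4c(c2)[C@@H](C#CC=O)[C@H](c2ccc(OC)cc2)O4)O3)cc1
F9 | step 15 | 2,4-dihydroxy-6-V-benzaldehyde | COc1ccc(/C=C/c2cc(OC)cc3c2[C@@H](c2cc(OC)cc(OC)c2)[C@H](c2ccc4c(c2)[C@@H](c2cc(O)cc(O)c2C=O)[C@H](c2ccc(OC)cc2)O4)O3)cc1
F10 | step 15 | 2-hydroxy-4-methoxy-6-V-benzaldehyde | COc1ccc(/C=C/c2cc(OC)cc3c2[C@@H](c2cc(OC)cc(OC)c2)[C@H](c2ccc4c(c2)[C@@H](c2cc(OC)cc(O)c2C=O)[C@H](c2ccc(OC)cc2)O4)O3)cc1
F11 | step 21 | octa-O-methyl ring-1 4-carbaldehyde (39 with CHO in place of the 4-methoxystyryl group) | O=Cc1cc(OC)cc2c1[C@@H](c1cc(OC)cc(OC)c1)[C@H](c1ccc3c(c1)[C@@H](c1cc(OC)cc4c1[C@@H](c1cc(OC)cc(OC)c1)[C@H](c1ccc(OC)cc1)O4)[C@H](c1ccc(OC)cc1)O3)O2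
F12 | step 21 | octahydroxy ring-1 4-carbaldehyde | O=Cc1cc(O)cc2c1[C@@H](c1cc(O)cc(O)c1)[C@H](c1ccc3c(c1)[C@@H](c1cc(O)cc4c1[C@@H](c1cc(O)cc(O)c1)[C@H](c1ccc(O)cc1)O4)[C@H](c1ccc(O)cc1)O3)O2
F13 | step 21 | octakis(tert-butyldimethylsilyl) ether of F12 | O=Cc1cc(O[Si](C)(C)C(C)(C)C)cc2c1[C@@H](c1cc(O[Si](C)(C)C(C)(C)C)cc(O[Si](C)(C)C(C)(C)C)c1)[C@H](c1ccc3c(c1)[C@@H](c1cc(O[Si](C)(C)C(C)(C)C)cc4c1[C@@H](c1cc(O[Si](C)(C)C(C)(C)C)cc(O[Si](C)(C)C(C)(C)C)c1)[C@H](c1ccc(O[Si](C)(C)C(C)(C)C)cc1)O4)[C@H](c1ccc(O[Si](C)(C)C(C)(C)C)cc1)O3)O2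
F14 | step 21 | nonakis(tert-butyldimethylsilyl) ether of 40 | CC(C)(C)[Si](C)(C)Oc1ccc(/C=C/c2cc(O[Si](C)(C)C(C)(C)C)cc3c2[C@@H](c2cc(O[Si](C)(C)C(C)(C)C)cc(O[Si](C)(C)C(C)(C)C)c2)[C@H](c2ccc4c(c2)[C@@H](c2cc(O[Si](C)(C)C(C)(C)C)cc5c2[C@@H](c2cc(O[Si](C)(C)C(C)(C)C)cc(O[Si](C)(C)C(C)(C)C)c2)[C@H](c2ccc(O[Si](C)(C)C(C)(C)C)cc2)O5)[C@H](c2ccc(O[Si](C)(C)C(C)(C)C)cc2)O4)O3)cc1
A1 | alternative 1 | (2R,3R)-5-bromo-2-(4-methoxyphenyl)-3-[(2R,3R)-3-(3,5-dimethoxyphenyl)-6-methoxy-2-(4-methoxyphenyl)-2,3-dihydro-1-benzofuran-4-yl]-2,3-dihydro-1-benzofuran | Brc1ccc2c(c1)[C@@H](c1cc(OC)cc3c1[C@@H](c1cc(OC)cc(OC)c1)[C@H](c1ccc(OC)cc1)O3)[C@H](c1ccc(OC)cc1)O2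
A2 | alternative 2 | nona-O-methyl target with a trimethylsilyl group on C7 of ring 2 | COc1ccc(/C=C/c2cc(OC)cc3c2[C@@H](c2cc(OC)cc(OC)c2)[C@H](c2cc([Si](C)(C)C)c4c(c2)[C@@H](c2cc(OC)cc5c2[C@@H](c2cc(OC)cc(OC)c2)[C@H](c2ccc(OC)cc2)O5)[C@H](c2ccc(OC)cc2)O4)O3)cc1
A3 | alternative 3 | nona-O-methyl ether of the target | COc1ccc(/C=C/c2cc(OC)cc3c2[C@@H](c2cc(OC)cc(OC)c2)[C@H](c2ccc4c(c2)[C@@H](c2cc(OC)cc5c2[C@@H](c2cc(OC)cc(OC)c2)[C@H](c2ccc(OC)cc2)O5)[C@H](c2ccc(OC)cc2)O4)O3)cc1
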